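A leftover is what I reckon with in this flask: the nucleophile still free once the buffer acid has protonated its share.

| setting | gamma | alpha | beta | flask |
|---|---|---|---|---|
| electrophile | 0.050 M | 0.050 M | 0.050 M | 0.050 M |
| nucleophile | 0.030 M | 0.045 M | 0.060 M | 0.0600 M |
| buffer base | 0.025 M | 0.025 M | 0.025 M | 0.0250 M |
| buffer acid | 0.015 M | 0.015 M | 0.030 M | 0.0150 M |
| remark | run made earlier | run made earlier | run made earlier |  |
| time |  |  |  | 4.0 h |

| run | time / h | electrophile / % | target / % |
|---|---|---|---|
| gamma | 0.333 | 85.3 | 15.5 |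
| gamma | 0.667 | 82.5 | 16.0 |
| gamma | 1.00 | 84.5 | 14.4 |
| gamma | 1.33 | 84.4 | 14.4 |
| gamma | 1.50 | 85.7 | 15.6 |
| gamma | 2.00 | 86.4 | 15.7 |
| gamma | 2.50 | 84.9 | 16.6 |
| alpha | 0.133 | 80.7 | 21.1 |
| alpha | 0.333 | 72.3 | 29.7 |
| alpha | 0.667 | 70.0 | 29.5 |
| alpha | 1.00 | 70.4 | 30.5 |
| alpha | 1.33 | 69.6 | 29.3 |
| alpha | 2.00 | 71.7 | 28.9 |
| alpha | 2.50 | 71.0 | 30.2 |
| beta | 0.200 | 74.4 | 25.4 |
| beta | 0.667 | 71.6 | 29.8 |
| beta | 1.00 | 69.6 | 31.5 |
| beta | 1.50 | 69.8 | 29.5 |
| beta | 2.50 | 71.3 | 29.9 |

(scatter of a reading: 1 percentage point)

- the numbers in the tables scatter by 1 percentage point (one standard deviation)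
- the earlier runs do not show the pH; that part of a forecast is a guess

* part of the electrophile that has reacted at 4.0 h
* pH of the solution at 4.0 h

1. I assume the buffer acid protonates 0.0150 M of nucleophile, so the 0.0600 M charged to this flask leaves 0.0450 M.
2. I assume each coupling uses one nucleophile and releases one acid, which protonates a second nucleophile. So c(target) stops at 0.02250 M, half the leftover: this is the target ceiling.
3. I test this on the runs. Divided by the electrophile charged, the ceiling is 15.0 % for gamma, 30.0 % for alpha and 30.0 % for beta. The last target readings are 16.6 %, 30.2 % and 29.9 %, with a scatter of 1 percentage point.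
4. In this flask the ceiling lies below c(electrophile). So nucleophile, though charged above electrophile, is the limiting reagent in my reckoning.
5. This flask has a higher ceiling than alpha, but alpha already reads 29.7 % at 0.333 h, and this flask gets a longer 4.0 h. I treat any shortfall in time as a correction below the scatter and commit to 45.0 %.
6. The runs show no pH, so I reckon none.

The forecast gives 45 % and pH 7, and says: “The reaction therefore ends when free nucleophile runs out, not at a true equilibrium.”

At 4.0 h the flask gives 45.0 % reacted and pH 6.29.

    electrophile + nucleophile ⇌ acid + target + leaving group (K = 1.30 × 10⁻⁴ M, k = 1.80 M⁻¹ min⁻¹)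
    protonated nucleophile ⇌ nucleophile + acid, settled at all times (K = 1.00 × 10⁻⁹ M)
    buffer acid ⇌ buffer base + acid, settled at all times (K = 2.50 × 10⁻⁴ M)

The flask stands at its ceiling share of 45.0 %, with 0.12 % of its nucleophile charge free and 55 % of its electrophile charge unreacted. The neighbour flask, charged with 0.20 M of electrophile, has the same leftover and the same ceiling of 0.0225 M. Over its larger charge that ceiling is 11.2 %. The neighbour flask gives 11.3 % reacted at 4.0 h, with 88.7 % of its electrophile charge remaining and 0.048 % of its nucleophile charge free.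

The readings stem from a simulated flask on assumed constants, noise included.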